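**Strategy**

- Retrosynthetic cuts, in order: the C15–O bond, the C1/C10 oxirane, the ester C–O bonds at O8 and O3, the lactone O6–C12 bond, then the C8–C9 bond of the ten-membered ring in a retro-oxy-Cope sense (which restores a C1–C6 bond), and last the C6–C7 bond between a cyclohexenone and a five-carbon dienyl metal (C7, C8, C11–C13).
- Enabling feature: in the carbocycle C1–C10 the oxygen on C6 lies 1,5 to the E C1=C10 alkene (the later epoxide), and the Z C4=C5 alkene with O3 beside it is a cyclohexene alkene opened out. C1–C6 with C9, C10, C14 and C15 are therefore the ten carbons of carvone.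
- Forward order: the six-membered ring is bought as (R)-carvone and re-oxidised at C6, the dienyl unit is added at C6, an anionic oxy-Cope shift enlarges six to ten, the γ-lactone is closed at O6–C12, and the oxirane and the C15 hydroxyl come last.
- Stereochemistry: C3 from Luche reduction of carvone followed by Mitsunobu inversion. The carvone stereocentre (C1) is consumed and relayed through a chair transition state to C8, where silicon is later exchanged for oxygen with retention. C7 (protonation) and C6 (hydride) both come from attack on the outer face of the as-formed ring, and C1/C10 from peripheral peracid attack on the E alkene. The Z C4=C5 geometry is inherited from the ring.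

Key step: step 11

Remark: germacranolide numbering is used for all intermediates (ring C1–C10, lactone carbons C11–C13, C14 on C10, C15 on C4), and it is assumed that the trans-lactone 28 reacts through the conformer with C14 on the β face, as is usual for 1(10)-ene germacranolides of this type.

**Route**

Step 1
Reactants: 1 (R)-(−)-carvone
Product: 2 (1R,5R)-cis-carveol
Conditions: NaBH4, CeCl3·7H2O, MeOH, 0 °C
Reagents that add atoms: none
Why: Luche 1,2-reduction of the enone, in which axial hydride delivery should give the carbinol (future C3) cis to the isopropenyl group.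

Step 2
Reactants: 2 (1R,5R)-cis-carveol
Product: 3 (1S,5R)-trans-carveyl 4-nitrobenzoate
Conditions: 4-nitrobenzoic acid, PPh3, DIAD, THF, 0 °C to rt
Reagents that add atoms: 4-nitrobenzoic acid O=C(O)c1ccc(cc1)[N+](=O)[O-]
Why: Mitsunobu esterification proceeds with SN2 inversion at the carbinol carbon, which sets the S configuration of the future C3 trans to the isopropenyl group.

Step 3
Reactants: 3 (1S,5R)-trans-carveyl 4-nitrobenzoate
Product: 4 (1S,5R)-trans-carveol
Conditions: K2CO3 (cat.), MeOH, rt
Reagents that add atoms: none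
Why: base-catalysed transesterification cleaves the acyl–oxygen bond, so the inverted carbinol centre is not touched.

Step 4
Reactants: 4 (1S,5R)-trans-carveol
Product: 5 (1S,5R)-trans-carveol tert-butyldimethylsilyl ether
Conditions: TBSCl, imidazole, DMF, rt
Reagents that add atoms: tert-butyl(chloro)dimethylsilane CC(C)(C)[Si](C)(C)Cl
Why: standard imidazole-promoted silylation of a secondary allylic alcohol, giving an ether that survives the organometallic and hydride steps ahead.

Step 5
Reactants: 5 (1S,5R)-trans-carveol tert-butyldimethylsilyl ether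
Product: 6 (4S,6R)-4-[(tert-butyldimethylsilyl)oxy]-3-methyl-6-(prop-1-en-2-yl)cyclohex-2-en-1-one
Conditions: CrO3, 3,5-dimethylpyrazole, CH2Cl2, −20 °C
Reagents that add atoms: chromium trioxide O=[Cr](=O)=O
Why: allylic C–H oxidation of a ring methylene to the enone with the CrO3–3,5-dimethylpyrazole complex should take the only unhindered secondary allylic position (future C6), since the other ring allylic C–H is shielded by the silyloxy group, and the non-basic medium should leave the new α-centre (future C1) unepimerised and unconjugated.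

Step 6
Reactants: 7 ethynylmagnesium bromide
Product: 8 benzyl(ethynyl)dimethylsilane
Conditions: BnMe2SiCl, THF, 0 °C to rt
Reagents that add atoms: benzyl(chloro)dimethylsilane C[Si](C)(Cl)Cc1ccccc1
Why: nucleophilic substitution at silicon by the alkynyl Grignard reagent installs a silyl group that can later be oxidised after fluoride debenzylation.

Step 7
Reactants: 9 2-bromoprop-2-en-1-ol
Product: 10 2-bromo-3-[(2-methoxypropan-2-yl)oxy]prop-1-ene
Conditions: 2-methoxypropene, PPTS (cat.), CH2Cl2, 0 °C
Reagents that add atoms: 2-methoxypropene C=C(C)OC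
Why: acid-catalysed addition of the alcohol to the enol ether gives a mixed acetal on O12 that cannot migrate to a neighbouring carbanion or alkoxide and is later removed under very mild acid.

Step 8
Reactants: 10 2-bromo-3-[(2-methoxypropan-2-yl)oxy]prop-1-ene; 8 benzyl(ethynyl)dimethylsilane
Product: 11 benzyl{3-[(2-methoxypropan-2-yl)oxymethyl]but-3-en-1-yn-1-yl}dimethylsilane
Conditions: Pd(PPh3)2Cl2 (cat.), CuI (cat.), Et3N, THF, rt to 40 °C
Reagents that add atoms: none
Why: Sonogashira coupling of a vinyl bromide with a terminal silylalkyne forms the C7–C11 bond.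

Step 9
Reactants: 11 benzyl{3-[(2-methoxypropan-2-yl)oxymethyl]but-3-en-1-yn-1-yl}dimethylsilane
Product: 12 tributyl{(1E)-1-[benzyl(dimethyl)silyl]-3-[(2-methoxypropan-2-yl)oxymethyl]buta-1,3-dien-2-yl}stannane
Conditions: Bu3SnH, Pd(PPh3)4 (cat.), THF, 0 °C
Reagents that add atoms: tributyltin hydride CCCC[SnH](CCCC)CCCC
Why: palladium-catalysed syn-hydrostannation of a conjugated silyl enyne should place tin on C7, the alkyne carbon next to the alkenyl group and away from the bulky silyl terminus, and syn addition puts silicon trans to tin.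

Step 10
Reactants: 12 tributyl{(1E)-1-[benzyl(dimethyl)silyl]-3-[(2-methoxypropan-2-yl)oxymethyl]buta-1,3-dien-2-yl}stannane; 6 (4S,6R)-4-[(tert-butyldimethylsilyl)oxy]-3-methyl-6-(prop-1-en-2-yl)cyclohex-2-en-1-one
Product: 15 tertiary dienyl carbinol (hydroxyl cis to isopropenyl), via dienyllithium 13 (not isolated), via dienylcerium dichloride 14 (not isolated)
Conditions: n-BuLi, THF, −78 °C; CeCl3, −78 °C; then 6, −78 °C; H2O
Reagents that add atoms: none
Why: tin–lithium exchange with retention of alkene geometry, transmetalation to the weakly basic organocerium and 1,2-addition to the enone should form the C6–C7 bond on the carbonyl face anti to the adjacent isopropenyl group, which places the two alkenyl groups trans; the minor C6 epimer is removed by chromatography.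

Step 11
Reactants: 15 tertiary dienyl carbinol (hydroxyl cis to isopropenyl)
Product: 18 (1(10)E,4Z)-8β-silyl germacra-1(10),4,11(13)-trien-6-one with H7 α, via potassium alkoxide 16 (not isolated), via potassium dienolate 17 (not isolated)
Conditions: KH, 18-crown-6, THF, 0 °C to rt; then AcOH, THF, −78 °C
Reagents that add atoms: none
Why: Deprotonation gives the naked potassium alkoxide 16, which should undergo an alkoxide-accelerated concerted [3,3]-sigmatropic shift over C8=C7–C6–C1–C10=C9 in a chair array, the C8–C9 bond forming as the C1–C6 ring bond breaks and the resulting dienolate 17 making the step irreversible. The closest known reaction type is the anionic oxy-Cope ring expansion of trans-1,2-dialkenylcyclohexanols to (E)-cyclodec-5-enones. The ten-membered carbocycle is thus closed by a six-to-ten ring enlargement and not by end-to-end cyclisation, so neither high dilution nor macrocyclisation entropy is at issue. C8 is set by chirality transfer from the carvone stereocentre (C1) through the chair in which C2 is equatorial (hence the E C1=C10 alkene) and silicon, trans to C6 on the vinylsilane, is equatorial; C7 is set by kinetic α-protonation of the dienolate on its open outer face, which puts C11 cis to the silyl group. The step needs periselectivity for the exocyclic vinylsilane over the endocyclic C4=C5 bond, secured because the C1–C6 bond lies close to the nodal plane of the ring alkene, and it needs chair rather than boat topology, which the trans arrangement of the two alkenyl groups provides. Silicon on C8 leaves the enolate without a β-leaving group and sits out of reach of the alkoxide, so neither elimination nor silyl transfer to oxygen should compete, and the Z C4=C5 alkene is carried through as a spectator.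

Step 12
Reactants: 18 (1(10)E,4Z)-8β-silyl germacra-1(10),4,11(13)-trien-6-one with H7 α
Product: 19 6α-hydroxy germacratriene with the O12 acetal intact
Conditions: NaBH4, CeCl3·7H2O, MeOH, −78 °C
Reagents that add atoms: none
Why: Luche 1,2-reduction, in which hydride should add to the exposed outer face of the C6 carbonyl in the as-formed ring conformer and so set C6 with its oxygen placed for the trans-fused lactone, while the cold, weakly basic medium spares the epimerisable C7.

Step 13
Reactants: 19 6α-hydroxy germacratriene with the O12 acetal intact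
Product: 20 6α,12-diol
Conditions: PPTS (cat.), MeOH, 0 °C
Reagents that add atoms: none
Why: acid-catalysed acetal exchange with methanol frees O12 under conditions mild enough to leave the silyl ether, the carbon-bound silane and the acid-sensitive 1(10),4-diene intact.

Step 14
Reactants: 20 6α,12-diol
Product: 23 8β-[benzyl(dimethyl)silyl]-3-silyloxy germacra-1(10),4,11(13)-trien-12,6α-olide, via hydroxy enal 21 (not isolated), via lactol 22 (not isolated)
Conditions: TEMPO (cat.), PhI(OAc)2, CH2Cl2, rt
Reagents that add atoms: none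
Why: oxoammonium-mediated oxidative lactonisation of a 2-methylene-1,4-diol, in which the primary allylic alcohol is oxidised selectively, the enal is trapped by the C6 hydroxyl as the five-membered lactol and this is oxidised on to the α-methylene γ-lactone, closing O6–C12 with the trans fusion fixed by C6 and C7.

Step 15
Reactants: 23 8β-[benzyl(dimethyl)silyl]-3-silyloxy germacra-1(10),4,11(13)-trien-12,6α-olide
Product: 24 8β-[benzyl(dimethyl)silyl]-3-hydroxy germacratrienolide
Conditions: HF·pyridine, pyridine, THF, 0 °C to rt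
Reagents that add atoms: none
Why: buffered fluoride cleavage of the silyl ether, which is too weakly nucleophilic to attack the carbon-bound benzyldimethylsilyl group and too weakly acidic to harm the diene or the α-methylene lactone.

Step 16
Reactants: 24 8β-[benzyl(dimethyl)silyl]-3-hydroxy germacratrienolide
Product: 25 3-acetoxy-8β-[benzyl(dimethyl)silyl] germacratrienolide
Conditions: Ac2O, pyridine, DMAP (cat.), CH2Cl2, 0 °C to rt
Reagents that add atoms: acetic anhydride CC(=O)OC(C)=O
Why: DMAP-catalysed acylation of the only free hydroxyl.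

Step 17
Reactants: 25 3-acetoxy-8β-[benzyl(dimethyl)silyl] germacratrienolide
Product: 27 3-acetoxy-8β-hydroxy germacra-1(10),4,11(13)-trien-12,6α-olide, via silanol 26 (not isolated)
Conditions: Bu4NF, THF, 0 °C; then KHCO3, 30% aq. H2O2, MeOH, 0 °C to rt
Reagents that add atoms: hydrogen peroxide OO
Why: Tamao–Fleming oxidation of the benzyldimethylsilyl group, in which fluoride expels benzyl as toluene to give the silanol and peroxide then drives the 1,2-shift of C8 from silicon to oxygen with retention, so O8 takes the configuration set in step 11; brief, bicarbonate-buffered treatment should spare the acetate and the α-methylene lactone and avoid relactonisation onto O8.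

Step 18
Reactants: 27 3-acetoxy-8β-hydroxy germacra-1(10),4,11(13)-trien-12,6α-olide
Product: 28 3-acetoxy-8β-methacryloyloxy germacra-1(10),4,11(13)-trien-12,6α-olide
Conditions: methacrylic anhydride, Et3N, DMAP (cat.), CH2Cl2, 0 °C to rt
Reagents that add atoms: methacrylic anhydride C=C(C)C(=O)OC(=O)C(C)=C
Why: DMAP-catalysed esterification of the secondary C8 hydroxyl with the anhydride.

Step 19
Reactants: 28 3-acetoxy-8β-methacryloyloxy germacra-1(10),4,11(13)-trien-12,6α-olide
Product: 29 (1R,10R)-1,10-epoxide of 28
Conditions: mCPBA, NaHCO3, CH2Cl2, 0 °C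
Reagents that add atoms: 3-chloroperoxybenzoic acid OOC(=O)c1cccc(Cl)c1
Why: Prilezhaev epoxidation, in which C1=C10 is the only alkene neither conjugated to a carbonyl nor flanked by two allylic oxygens, and syn addition to the exposed outer face of the E alkene in the lactone-locked conformer with C14 on the β face should give the (1R,10R) oxirane.

Step 20
Reactants: 29 (1R,10R)-1,10-epoxide of 28
Product: 30 CNP0319155.1
Conditions: SeO2 (cat.), t-BuOOH, CH2Cl2, rt
Reagents that add atoms: selenium dioxide O=[Se]=O (delivers the oxygen); tert-butyl hydroperoxide CC(C)(C)OO (terminal oxidant that restores it)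
Why: selenium dioxide allylic hydroxylation (ene reaction followed by [2,3]-sigmatropic shift) should attack the more substituted end of the one remaining trisubstituted alkene and, of the two allylic groups on C4, the methyl cis to H5 rather than the acetoxy-bearing methine, so only C15 is hydroxylated and the Z geometry is kept.

**Compound list**

1 | (R)-(−)-carvone | CC1=CC[C@H](CC1=O)C(C)=C | starting material
2 | (1R,5R)-cis-carveol | C1C=C(C)[C@H](O)C[C@@H]1C(C)=C | intermediate
3 | (1S,5R)-trans-carveyl 4-nitrobenzoate | C1C=C(C)[C@@H](OC(=O)c2ccc(cc2)[N+](=O)[O-])C[C@@H]1C(C)=C | intermediate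
4 | (1S,5R)-trans-carveol | C1C=C(C)[C@@H](O)C[C@@H]1C(C)=C | intermediate
5 | (1S,5R)-trans-carveol tert-butyldimethylsilyl ether | C1C=C(C)[C@@H](O[Si](C)(C)C(C)(C)C)C[C@@H]1C(C)=C | intermediate
6 | (4S,6R)-4-[(tert-butyldimethylsilyl)oxy]-3-methyl-6-(prop-1-en-2-yl)cyclohex-2-en-1-one | O=C1C=C(C)[C@@H](O[Si](C)(C)C(C)(C)C)C[C@@H]1C(C)=C | intermediate
7 | ethynylmagnesium bromide | C#C[Mg]Br | starting material
8 | benzyl(ethynyl)dimethylsilane | C#C[Si](C)(C)Cc1ccccc1 | intermediate
9 | 2-bromoprop-2-en-1-ol | C=C(Br)CO | starting material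
10 | 2-bromo-3-[(2-methoxypropan-2-yl)oxy]prop-1-ene | C=C(Br)COC(C)(C)OC | intermediate
11 | benzyl{3-[(2-methoxypropan-2-yl)oxymethyl]but-3-en-1-yn-1-yl}dimethylsilane | C=C(COC(C)(C)OC)C#C[Si](C)(C)Cc1ccccc1 | intermediate
12 | tributyl{(1E)-1-[benzyl(dimethyl)silyl]-3-[(2-methoxypropan-2-yl)oxymethyl]buta-1,3-dien-2-yl}stannane (Si trans to Sn) | CCCC[Sn](CCCC)(CCCC)/C(=C/[Si](C)(C)Cc1ccccc1)C(=C)COC(C)(C)OC | intermediate
13 | 1-[benzyl(dimethyl)silyl]-3-[(2-methoxypropan-2-yl)oxymethyl]buta-1,3-dien-2-yllithium (Si trans to Li) | [Li]/C(=C/[Si](C)(C)Cc1ccccc1)C(=C)COC(C)(C)OC | intermediate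
14 | corresponding dienylcerium dichloride (Si trans to Ce) | Cl[Ce](Cl)/C(=C/[Si](C)(C)Cc1ccccc1)C(=C)COC(C)(C)OC | intermediate
15 | (1R,4S,6R)-1-{(1E)-1-[benzyl(dimethyl)silyl]-3-[(2-methoxypropan-2-yl)oxymethyl]buta-1,3-dien-2-yl}-4-[(tert-butyldimethylsilyl)oxy]-3-methyl-6-(prop-1-en-2-yl)cyclohex-2-en-1-ol (OH cis to isopropenyl, silyloxy trans to it) | O[C@]1(/C(=C/[Si](C)(C)Cc2ccccc2)C(=C)COC(C)(C)OC)C=C(C)[C@@H](O[Si](C)(C)C(C)(C)C)C[C@@H]1C(C)=C | intermediate
16 | potassium alkoxide of 15 | [K+].[O-][C@]1(/C(=C/[Si](C)(C)Cc2ccccc2)C(=C)COC(C)(C)OC)C=C(C)[C@@H](O[Si](C)(C)C(C)(C)C)C[C@@H]1C(C)=C | intermediate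
17 | potassium 6-oxido-germacra-1(10)E,4Z,6,11(13)-tetraene dienolate (8β-silyl, C5 cis to C11 on the enolate) | [K+].C[Si](C)(Cc2ccccc2)[C@@H]1C/C(C)=C/C[C@H](O[Si](C)(C)C(C)(C)C)/C(C)=C\C([O-])=C1/C(=C)COC(C)(C)OC | intermediate
18 | (3S)-8β-[benzyl(dimethyl)silyl]-3-[(tert-butyldimethylsilyl)oxy]-12-[(2-methoxypropan-2-yl)oxy]germacra-1(10)E,4Z,11(13)-trien-6-one, H7 α (cis to H8) | C[Si](C)(Cc2ccccc2)[C@@H]1C/C(C)=C/C[C@H](O[Si](C)(C)C(C)(C)C)/C(C)=C\C(=O)[C@@H]1C(=C)COC(C)(C)OC | intermediate
19 | 6α-alcohol of 18 (H6 β, O12 acetal intact) | C[Si](C)(Cc2ccccc2)[C@@H]1C/C(C)=C/C[C@H](O[Si](C)(C)C(C)(C)C)/C(C)=C\[C@@H](O)[C@@H]1C(=C)COC(C)(C)OC | intermediate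
20 | 8β-[benzyl(dimethyl)silyl]-3-[(tert-butyldimethylsilyl)oxy]germacra-1(10)E,4Z,11(13)-triene-6α,12-diol | C[Si](C)(Cc2ccccc2)[C@@H]1C/C(C)=C/C[C@H](O[Si](C)(C)C(C)(C)C)/C(C)=C\[C@@H](O)[C@@H]1C(=C)CO | intermediate
21 | 6α-hydroxy-12-al (2-substituted acrolein) | C[Si](C)(Cc2ccccc2)[C@@H]1C/C(C)=C/C[C@H](O[Si](C)(C)C(C)(C)C)/C(C)=C\[C@@H](O)[C@@H]1C(=C)C=O | intermediate
22 | 12,6α-lactol (both anomers) | C[Si](C)(Cc3ccccc3)[C@@H]1C/C(C)=C/C[C@H](O[Si](C)(C)C(C)(C)C)/C(C)=C\[C@H]2OC(O)C(=C)[C@@H]21 | intermediate
23 | 8β-[benzyl(dimethyl)silyl]-3-[(tert-butyldimethylsilyl)oxy]germacra-1(10)E,4Z,11(13)-trien-12,6α-olide (trans-fused) | C[Si](C)(Cc3ccccc3)[C@@H]1C/C(C)=C/C[C@H](O[Si](C)(C)C(C)(C)C)/C(C)=C\[C@H]2OC(=O)C(=C)[C@@H]21 | intermediate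
24 | 8β-[benzyl(dimethyl)silyl]-3-hydroxygermacra-1(10)E,4Z,11(13)-trien-12,6α-olide | C[Si](C)(Cc3ccccc3)[C@@H]1C/C(C)=C/C[C@H](O)/C(C)=C\[C@H]2OC(=O)C(=C)[C@@H]21 | intermediate
25 | 3-acetoxy-8β-[benzyl(dimethyl)silyl]germacra-1(10)E,4Z,11(13)-trien-12,6α-olide | C[Si](C)(Cc3ccccc3)[C@@H]1C/C(C)=C/C[C@H](OC(C)=O)/C(C)=C\[C@H]2OC(=O)C(=C)[C@@H]21 | intermediate
26 | 3-acetoxy-8β-(hydroxydimethylsilyl)germacra-1(10)E,4Z,11(13)-trien-12,6α-olide | C[Si](C)(O)[C@@H]1C/C(C)=C/C[C@H](OC(C)=O)/C(C)=C\[C@H]2OC(=O)C(=C)[C@@H]21 | intermediate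
27 | 3-acetoxy-8β-hydroxygermacra-1(10)E,4Z,11(13)-trien-12,6α-olide | O[C@@H]1C/C(C)=C/C[C@H](OC(C)=O)/C(C)=C\[C@H]2OC(=O)C(=C)[C@@H]21 | intermediate
28 | 3-acetoxy-8β-methacryloyloxygermacra-1(10)E,4Z,11(13)-trien-12,6α-olide | C=C(C)C(=O)O[C@@H]1C/C(C)=C/C[C@H](OC(C)=O)/C(C)=C\[C@H]2OC(=O)C(=C)[C@@H]21 | intermediate
29 | (1R,10R)-1,10-epoxy-3-acetoxy-8β-methacryloyloxygermacra-4Z,11(13)-dien-12,6α-olide | C=C(C)C(=O)O[C@@H]1C[C@@]2(C)O[C@@H]2C[C@H](OC(C)=O)/C(C)=C\[C@H]2OC(=O)C(=C)[C@@H]21 | intermediate
30 | CNP0319155.1, the 15-hydroxy derivative of 29 (1R,3S,6R,7R,8R,10R) | C=C(C)C(=O)O[C@@H]1C[C@@]2(C)O[C@@H]2C[C@H](OC(C)=O)/C(CO)=C\[C@H]2OC(=O)C(=C)[C@@H]21 | target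

**Step count and risks**

Total step count: 20. Longest linear sequence: 16 steps (steps 1–5 and 10–20, from carvone).

Steps most likely to fail:

Step 11. The potassium alkoxide may fragment and recombine, or undergo a 1,3-shift, instead of the concerted chair [3,3] shift, which would erode the chirality transfer to C8. The naked dienolate may also be protonated at the γ-carbon or on the wrong face, or C7 may epimerise during work-up. The fallback separates rearrangement from protonation and avoids the free alkoxide. Starting from carbinol 15, silylation with N-(trimethylsilyl)imidazole should give the trimethylsilyl ether F1. Thermolysis in a sealed tube (toluene, about 200 °C) would effect the neutral siloxy-Cope rearrangement to the ten-membered silyl dienol ether F2, which can be isolated. Cleavage with MeLi in THF at 0 °C should give the lithium dienolate F3, and quenching with AcOH at −78 °C then returns to ketone 18.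

Step 19. The peracid may attack the wrong face of the C1=C10 alkene if the conformer with C14 on the α face is the one that reacts, giving the diastereomeric oxirane. The fallback inverts the facial outcome by mechanism rather than by conformer control. Starting from diene 28, NBS in aqueous THF at 0 °C should give, by anti addition with water entering at the tertiary carbon, the 1-bromo-10-hydroxy bromohydrin F4. Ring closure with Ag2O in THF displaces bromide with inversion at C1 and so places the oxygen on the face opposite to the one the electrophile attacked, returning to epoxide 29.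

Step 20. The ene reaction may be sluggish because the C4=C5 alkene is flanked by two allylic acyloxy groups, and prolonged exposure risks over-oxidation of C15 to the enal and opening of the oxirane by selenous acid. The fallback accepts the over-oxidation and corrects the oxidation level afterwards. Starting from epoxide 29, stoichiometric SeO2 in dioxane at 70 °C should carry the oxidation through to the C15 enal F5, and NaBH4 with CeCl3·7H2O in MeOH at −78 °C should then reduce only the aldehyde, returning to target 30.

Further compounds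
F1 | step 11 | trimethylsilyl ether of carbinol 15 | C[Si](C)(C)O[C@]1(/C(=C/[Si](C)(C)Cc2ccccc2)C(=C)COC(C)(C)OC)C=C(C)[C@@H](O[Si](C)(C)C(C)(C)C)C[C@@H]1C(C)=C
F2 | step 11 | 6-(trimethylsilyloxy)germacra-1(10)E,4Z,6,11(13)-tetraene silyl dienol ether (8β-silyl) | C[Si](C)(Cc2ccccc2)[C@@H]1C/C(C)=C/C[C@H](O[Si](C)(C)C(C)(C)C)/C(C)=C\C(O[Si](C)(C)C)=C1/C(=C)COC(C)(C)OC
F3 | step 11 | lithium dienolate corresponding to 17 | [Li+].C[Si](C)(Cc2ccccc2)[C@@H]1C/C(C)=C/C[C@H](O[Si](C)(C)C(C)(C)C)/C(C)=C\C([O-])=C1/C(=C)COC(C)(C)OC
F4 | step 19 | 1-bromo-10-hydroxy bromohydrin of 28 | C=C(C)C(=O)O[C@@H]1C[C@@](C)(O)[C@@H](Br)C[C@H](OC(C)=O)/C(C)=C\[C@H]2OC(=O)C(=C)[C@@H]21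
F5 | step 20 | C15 enal of 29 (15-oxo) | C=C(C)C(=O)O[C@@H]1C[C@@]2(C)O[C@@H]2C[C@H](OC(C)=O)/C(C=O)=C\[C@H]2OC(=O)C(=C)[C@@H]21
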